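The leftover came first: at 0.950 equiv of L, G outlasts L, so the excess of G over L opens at 5.00 % of the charge and widens with every J, since J costs a second L. L is the limiting reagent in gamma and epsilon.

| flask | G | L | remark | time |
|---|---|---|---|---|
| Monday's | 0.050 M | 0.95 equiv | run made earlier |  |
| Friday's | 0.075 M | 0.95 equiv | run made earlier |  |
| Saturday's | 0.10 M | 1.9 equiv | run made earlier |  |
| epsilon | 0.10 M | 0.950 equiv |  | 25 h |
| gamma | 0.10 M | 0.950 equiv |  | 20 h |

| run | time / h | Z / % | G / % | E / % | J / % |
|---|---|---|---|---|---|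
| Monday's | 1.33 | 11 | 87 | 1 | 2 |
| Monday's | 4.00 | 19 | 70 | 12 | 0 |
| Monday's | 8.00 | 27 | 54 | 11 | 2 |
| Monday's | 12.0 | 29 | 41 | 13 | 3 |
| Monday's | 15.0 | 37 | 44 | 17 | 0 |
| Friday's | 1.33 | 14 | 84 | 0 | 0 |
| Friday's | 4.00 | 26 | 58 | 9 | 4 |
| Friday's | 8.00 | 37 | 48 | 17 | 2 |
| Friday's | 12.0 | 38 | 36 | 21 | 4 |
| Friday's | 15.0 | 41 | 32 | 15 | 6 |
| Saturday's | 3.00 | 42 | 36 | 13 | 6 |
| Saturday's | 6.00 | 51 | 16 | 21 | 11 |
| Saturday's | 10.0 | 50 | 8 | 24 | 16 |
| Saturday's | 12.0 | 51 | 2 | 29 | 18 |
| Saturday's | 15.0 | 52 | 7 | 24 | 20 |

(each reading ± 2 percentage points)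

- which of these there is most of at the end, counted by the G in it, epsilon (Z / G / J / E)
- which of these there is most of at the end, counted by the G in it, gamma (Z / G / J / E)
- amount of the one of these that there is most of at the end, in percent of the G charged, epsilon
- amount of the one of these that there is most of at the end, in percent of the G charged, gamma

- the numbers in the tables scatter by 2 percentage points (one standard deviation)

I drew the curve for gamma from these runs. Friday's last G, rescaled to 0.10 M on a second-order clock, gave a half-time of 5.29 h for equal charges, so I took G to start falling at 0.189 h⁻¹ of its charge. Saturday's last 4 readings gave ρ, the amount of E per amount of Z, as 0.480. My rule, with ρ held at that reading, was that Z is the charge minus G and J, divided by one plus ρ.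

Neglecting J, I put the crossing of G and Z near 7.83 h. Equal charges would have run into 20.9 % at 20 h and 17.5 % at 25 h. Saturday's flask started from the same G with twice the L, so I took J as that flask's last reading of 20 % divided by 2, or 10.0 %, which made my estimate of the excess 15.0 %. Adding half of that excess as the correction put G at 28.4 % in gamma and 25.0 % in epsilon. Z came to 41.6 % in gamma and 43.9 % in epsilon.

The forecast also named Z, at 48.5 % in gamma and 50 % in epsilon, holding that E “comes from G in parallel with Z”.

The flasks gave Z 43.4 % in gamma and 44.5 % in epsilon.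

    G + L → Z (k = 2.01 M⁻¹ h⁻¹)
    G + L → X (k = 0.195 M⁻¹ h⁻¹)
    L + Z → J (k = 0.197 M⁻¹ h⁻¹)
    L + X → J (k = 3.80 M⁻¹ h⁻¹)
    Z ⇌ E (K = 0.510, k = 0.233 h⁻¹)

Z passes into E with a forward half-life of 3.0 h, the way back not counted, short against the 25 h of epsilon, and in gamma Z is made 2.24 times faster than used up at 2.98 h, each step taken net. Taking also X, the mono adduct at the other site, from the charge, ρ turns gamma's final G, J and X into Z 44.0 %, and the neighbour of gamma with 1.60 equiv of L into 51.1 %, where that flask held 50.1 %.

(All runs were computed with made-up constants; noise was put on by code.)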